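**Retrosynthetic overview**

1. Target 30 comes from 28 by removal of two silyl and four MOM groups; the enone of 28 comes from ring A salicylaldehyde 22 and ring B (E)-vinyl iodide 25 (aldehyde-selective alkenylation, then oxidation).
2. The formyl group of 22 is put ortho to the ring A phenol that is freed when lactone 13 is opened; ketone 21 comes from lactone 13 and ring C aryllithium 20.
3. Lactone 13 comes from aryl (Z)-cinnamate 12 by a catalytic enantioselective intramolecular Diels–Alder reaction (the new step): Z alkene gives C-5/C-6 cis, trans ring fusion gives C-1/C-6 trans.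
4. 12 comes from dienylphenol 5 (Suzuki coupling of 2 with dienylboronate 4) and ring D arylpropiolic acid 10 (esterification, Z-selective semihydrogenation).
5. Ring order: rings A to D are bought as benzenoid starting materials; the cyclohexene ring and a temporary lactone ring form together in step 9; the lactone ring is opened in step 13.

Assumption and labels: the SMILES is taken literally, (1S,5S,6S) on the cyclohexene (ring A aryl at C-1 trans to the aroyl group at C-6, aroyl cis to the 4-hydroxyphenyl at C-5); ring A = dihydroxyphenyl carrying the cyclohexene and the enone carbonyl, ring B = 2,4-dihydroxyphenyl on the enone, ring C = prenylated aroyl ring, ring D = 4-hydroxyphenyl.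

**Route**

Step 1
Reactants: 1 2-iodobenzene-1,3-diol
Product: 2 2-iodo-3-(triisopropylsilyloxy)phenol
Conditions: TIPSCl (1.0 equiv), imidazole, DMF, 0 °C to rt; bis-ether and recovered 1 separated and recycled
Reagents that add atoms: triisopropylsilyl chloride, CC(C)[Si](Cl)(C(C)C)C(C)C
Why: Silyl ether formation; one equivalent of silyl chloride on the symmetric diol gives mainly the mono-ether, which differentiates the two oxygens of ring A.

Step 2
Reactants: 3 2-methylbut-1-en-3-yne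
Product: 4 4,4,5,5-tetramethyl-2-[(1E)-3-methylbuta-1,3-dienyl]-1,3,2-dioxaborolane
Conditions: HBpin, Cp2Zr(H)Cl (5 mol%), Et3N (10 mol%), neat, 60 °C, sealed tube
Reagents that add atoms: pinacolborane, [H]B1OC(C)(C)C(C)(C)O1
Why: Zirconium-catalysed hydroboration of the terminal alkyne adds H–B syn and anti-Markovnikov, giving only the E dienylboronate and leaving the 1,1-disubstituted alkene alone.

Step 3
Reactants: 2 2-iodo-3-(triisopropylsilyloxy)phenol; 4 4,4,5,5-tetramethyl-2-[(1E)-3-methylbuta-1,3-dienyl]-1,3,2-dioxaborolane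
Product: 5 2-[(1E)-3-methylbuta-1,3-dienyl]-3-(triisopropylsilyloxy)phenol
Conditions: Pd(OAc)2 (3 mol%), SPhos (6 mol%), K3PO4, THF/H2O (10:1), 45 °C; product kept cold and used at once
Reagents that add atoms: none
Why: Suzuki–Miyaura coupling of the aryl iodide proceeds with retention of the E alkene geometry, and the bulky biaryl phosphine tolerates the two ortho substituents.

Step 4
Reactants: 6 4-hydroxybenzaldehyde
Product: 7 4-(triisopropylsilyloxy)benzaldehyde
Conditions: TIPSCl, imidazole, DMF, rt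
Reagents that add atoms: triisopropylsilyl chloride, CC(C)[Si](Cl)(C(C)C)C(C)C
Why: Imidazole-promoted silyl ether formation on the phenol.

Step 5
Reactants: 7 4-(triisopropylsilyloxy)benzaldehyde
Product: 8 [4-(2,2-dibromoethenyl)phenoxy]triisopropylsilane
Conditions: CBr4, PPh3, CH2Cl2, 0 °C
Reagents that add atoms: carbon tetrabromide, BrC(Br)(Br)Br
Why: Corey–Fuchs (Ramirez) dibromo-olefination of the aldehyde with the ylide from CBr4 and PPh3.

Step 6
Reactants: 8 [4-(2,2-dibromoethenyl)phenoxy]triisopropylsilane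
Product: 10 3-[4-(triisopropylsilyloxy)phenyl]prop-2-ynoic acid, via lithium arylacetylide 9 (not isolated)
Conditions: n-BuLi (2.1 equiv), THF, −78 °C; CO2 (g), −78 to 0 °C; aq. HCl to pH 3
Reagents that add atoms: carbon dioxide, O=C=O
Why: Second stage of the Corey–Fuchs sequence: bromine–lithium exchange, Fritsch–Buttenberg–Wiechell rearrangement and deprotonation give the lithium acetylide, which is carboxylated by CO2.

Step 7
Reactants: 5 2-[(1E)-3-methylbuta-1,3-dienyl]-3-(triisopropylsilyloxy)phenol; 10 3-[4-(triisopropylsilyloxy)phenyl]prop-2-ynoic acid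
Product: 11 2-[(1E)-3-methylbuta-1,3-dienyl]-3-(triisopropylsilyloxy)phenyl 3-[4-(triisopropylsilyloxy)phenyl]prop-2-ynoate
Conditions: DIC, DMAP (5 mol%), CH2Cl2, 0 °C, dark
Reagents that add atoms: none
Why: Steglich esterification; the neutral carbodiimide conditions at 0 °C keep the acid-sensitive o-dienylphenol intact and cap its hydroxyl.

Step 8
Reactants: 11 2-[(1E)-3-methylbuta-1,3-dienyl]-3-(triisopropylsilyloxy)phenyl 3-[4-(triisopropylsilyloxy)phenyl]prop-2-ynoate
Product: 12 2-[(1E)-3-methylbuta-1,3-dienyl]-3-(triisopropylsilyloxy)phenyl (2Z)-3-[4-(triisopropylsilyloxy)phenyl]prop-2-enoate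
Conditions: H2 (1 atm), Pd/CaCO3 poisoned with Pb(OAc)2 (Lindlar catalyst), quinoline, EtOAc, 0 °C; stopped after 1.0 equiv H2
Reagents that add atoms: none
Why: Lindlar semihydrogenation: syn delivery of H2 to the ynoate on the poisoned palladium surface gives the Z alkene, the alkyne being reduced much faster than the diene.

Step 9
Reactants: 12 2-[(1E)-3-methylbuta-1,3-dienyl]-3-(triisopropylsilyloxy)phenyl (2Z)-3-[4-(triisopropylsilyloxy)phenyl]prop-2-enoate
Product: 13 (6aS,7S,10aS)-9-methyl-1-(triisopropylsilyloxy)-7-[4-(triisopropylsilyloxy)phenyl]-6a,7,8,10a-tetrahydro-6H-benzo[c]chromen-6-one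
Conditions: 3,3-diphenyl-1-(o-tolyl)tetrahydro-1H,3H-pyrrolo[1,2-c][1,3,2]oxazaborole (20 mol%) in the enantiomer that leads to the 6aS,7S,10aS lactone, Tf2NH (18 mol%), CH2Cl2 (0.01 M), −40 to 0 °C
Reagents that add atoms: none
Why: Proposed new method: a catalytic enantioselective intramolecular Diels–Alder reaction of an aryl (Z)-cinnamate under chiral cationic oxazaborolidine activation; the triflimide-activated boron binds the ester carbonyl (with an α-C–H···O contact), which lowers the dienophile LUMO and cancels the usual conformational penalty of the lactone-type ester geometry so that the tethered diene (its unsubstituted terminus bonding first to the β-carbon) should close at or below 0 °C, the concerted suprafacial addition carries the Z geometry into the 6a,7-cis relationship, the exo-carbonyl transition state is preferred because only there does the planar 2-dienylaryl tether stay conjugated with the diene and the bulky catalyst-bound carbonyl point away from it (hence the trans 6a,10a ring fusion), and the aryl groups of the catalyst have to cover the Si face of the α-carbon so that the diene bonds to its Re face, giving 6aS,7S,10aS; the closest known reaction types are cationic oxazaborolidine-catalysed Diels–Alder reactions of acrylate and crotonate esters and thermal ester-tethered intramolecular Diels–Alder reactions.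

Step 10
Reactants: 14 benzene-1,3-diol
Product: 15 1,3-bis(methoxymethoxy)benzene
Conditions: MOMCl, iPr2NEt, CH2Cl2, 0 °C to rt
Reagents that add atoms: chloromethyl methyl ether, COCCl
Why: MOM ether (acetal) formation on both phenols by O-alkylation.

Step 11
Reactants: 15 1,3-bis(methoxymethoxy)benzene; 16 1-bromo-3-methylbut-2-ene
Product: 18 1,3-bis(methoxymethoxy)-2-(3-methylbut-2-enyl)benzene, via 2-lithio-1,3-bis(methoxymethoxy)benzene 17 (not isolated)
Conditions: n-BuLi, THF, 0 °C to rt, 1 h; then 16, 0 °C to rt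
Reagents that add atoms: none
Why: Directed ortho-metalation at C-2 between the two MOM ethers, then SN2 alkylation of the aryllithium with the allylic bromide.

Step 12
Reactants: 18 1,3-bis(methoxymethoxy)-2-(3-methylbut-2-enyl)benzene
Product: 19 1-bromo-2,4-bis(methoxymethoxy)-3-(3-methylbut-2-enyl)benzene
Conditions: NBS (1.0 equiv), MeCN, −20 °C, dark
Reagents that add atoms: N-bromosuccinimide, O=C1CCC(=O)N1Br
Why: Electrophilic aromatic bromination para to one MOM ether (the two open activated positions are equivalent), faster than attack on the trisubstituted alkene at low temperature.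

Step 13
Reactants: 19 1-bromo-2,4-bis(methoxymethoxy)-3-(3-methylbut-2-enyl)benzene; 13 (6aS,7S,10aS)-9-methyl-1-(triisopropylsilyloxy)-7-[4-(triisopropylsilyloxy)phenyl]-6a,7,8,10a-tetrahydro-6H-benzo[c]chromen-6-one
Product: 21 [2,4-bis(methoxymethoxy)-3-(3-methylbut-2-enyl)phenyl]{(1S,2S,6S)-2-[2-hydroxy-6-(triisopropylsilyloxy)phenyl]-4-methyl-6-[4-(triisopropylsilyloxy)phenyl]cyclohex-3-en-1-yl}methanone, via ring C aryllithium 20 (not isolated)
Conditions: 19 (1.2 equiv), n-BuLi (1.15 equiv), THF, −78 °C, 15 min; then 13 in THF, −78 °C, 1 h; sat. aq. NH4Cl at −78 °C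
Reagents that add atoms: none
Why: Bromine–lithium exchange, then nucleophilic acyl substitution on the aryl lactone (ketone synthesis from an ester); the cyclic lithium hemiketalate should persist at −78 °C, which prevents a second addition, and the three stereocentres are not touched.

Step 14
Reactants: 21 [2,4-bis(methoxymethoxy)-3-(3-methylbut-2-enyl)phenyl]{(1S,2S,6S)-2-[2-hydroxy-6-(triisopropylsilyloxy)phenyl]-4-methyl-6-[4-(triisopropylsilyloxy)phenyl]cyclohex-3-en-1-yl}methanone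
Product: 22 3-{(1S,5S,6S)-6-[2,4-bis(methoxymethoxy)-3-(3-methylbut-2-enyl)benzoyl]-3-methyl-5-[4-(triisopropylsilyloxy)phenyl]cyclohex-2-en-1-yl}-2-hydroxy-4-(triisopropylsilyloxy)benzaldehyde
Conditions: MgCl2, Et3N, (CH2O)n, THF, 65 °C
Reagents that add atoms: paraformaldehyde (as formaldehyde), C=O
Why: Casnati–Skattebøl ortho-formylation: the magnesium phenoxide delivers formaldehyde to the only free ortho position and a second formaldehyde oxidises the benzylic alkoxide by hydride transfer, while Et3N is too weak to enolise the hindered ketone.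

Step 15
Reactants: 23 2,4-dihydroxybenzaldehyde
Product: 24 2,4-bis(methoxymethoxy)benzaldehyde
Conditions: MOMCl, iPr2NEt, CH2Cl2, 0 to 40 °C
Reagents that add atoms: chloromethyl methyl ether, COCCl
Why: MOM ether formation on both phenols by O-alkylation.

Step 16
Reactants: 24 2,4-bis(methoxymethoxy)benzaldehyde
Product: 25 1-[(E)-2-iodoethenyl]-2,4-bis(methoxymethoxy)benzene
Conditions: CrCl2 (6 equiv), CHI3 (2 equiv), THF, 0 °C to rt
Reagents that add atoms: iodoform, IC(I)I
Why: Takai olefination: the geminal dichromium reagent from CHI3 and CrCl2 converts the aromatic aldehyde into the E vinyl iodide.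

Step 17
Reactants: 22 3-{(1S,5S,6S)-6-[2,4-bis(methoxymethoxy)-3-(3-methylbut-2-enyl)benzoyl]-3-methyl-5-[4-(triisopropylsilyloxy)phenyl]cyclohex-2-en-1-yl}-2-hydroxy-4-(triisopropylsilyloxy)benzaldehyde; 25 1-[(E)-2-iodoethenyl]-2,4-bis(methoxymethoxy)benzene
Product: 27 (2E)-3-[2,4-bis(methoxymethoxy)phenyl]-1-[3-{(1S,5S,6S)-6-[2,4-bis(methoxymethoxy)-3-(3-methylbut-2-enyl)benzoyl]-3-methyl-5-[4-(triisopropylsilyloxy)phenyl]cyclohex-2-en-1-yl}-2-hydroxy-4-(triisopropylsilyloxy)phenyl]prop-2-en-1-ol (both epimers at the carbinol carbon), via alkenylchromium dichloride 26 (not isolated)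
Conditions: CrCl2 (6 equiv), NiCl2 (2 mol%), DMF, rt, dark; pH 7 work-up; crude 27 oxidised at once
Reagents that add atoms: none
Why: Nozaki–Hiyama–Kishi coupling: the alkenylchromium reagent adds to the aldehyde but not to the hindered ketone, with retention of the E alkene; the new carbinol centre forms as both epimers and is erased in step 18.

Step 18
Reactants: 27 (2E)-3-[2,4-bis(methoxymethoxy)phenyl]-1-[3-{(1S,5S,6S)-6-[2,4-bis(methoxymethoxy)-3-(3-methylbut-2-enyl)benzoyl]-3-methyl-5-[4-(triisopropylsilyloxy)phenyl]cyclohex-2-en-1-yl}-2-hydroxy-4-(triisopropylsilyloxy)phenyl]prop-2-en-1-ol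
Product: 28 (2E)-3-[2,4-bis(methoxymethoxy)phenyl]-1-[3-{(1S,5S,6S)-6-[2,4-bis(methoxymethoxy)-3-(3-methylbut-2-enyl)benzoyl]-3-methyl-5-[4-(triisopropylsilyloxy)phenyl]cyclohex-2-en-1-yl}-2-hydroxy-4-(triisopropylsilyloxy)phenyl]prop-2-en-1-one
Conditions: MnO2 (activated, excess), CH2Cl2, rt
Reagents that add atoms: none
Why: MnO2 oxidation of the allylic and benzylic alcohol under neutral conditions converges both epimers to the enone without touching C-6.

Step 19
Reactants: 28 (2E)-3-[2,4-bis(methoxymethoxy)phenyl]-1-[3-{(1S,5S,6S)-6-[2,4-bis(methoxymethoxy)-3-(3-methylbut-2-enyl)benzoyl]-3-methyl-5-[4-(triisopropylsilyloxy)phenyl]cyclohex-2-en-1-yl}-2-hydroxy-4-(triisopropylsilyloxy)phenyl]prop-2-en-1-one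
Product: 29 (2E)-3-[2,4-bis(methoxymethoxy)phenyl]-1-[3-{(1S,5S,6S)-6-[2,4-bis(methoxymethoxy)-3-(3-methylbut-2-enyl)benzoyl]-5-(4-hydroxyphenyl)-3-methylcyclohex-2-en-1-yl}-2,4-dihydroxyphenyl]prop-2-en-1-one
Conditions: Bu4NF, AcOH (1:1, 3 equiv), THF, 0 °C
Reagents that add atoms: none
Why: Fluoride-mediated cleavage of the two aryl silyl ethers, buffered with acetic acid so that the chalcone and C-6 are not exposed to base.

Step 20
Reactants: 29 (2E)-3-[2,4-bis(methoxymethoxy)phenyl]-1-[3-{(1S,5S,6S)-6-[2,4-bis(methoxymethoxy)-3-(3-methylbut-2-enyl)benzoyl]-5-(4-hydroxyphenyl)-3-methylcyclohex-2-en-1-yl}-2,4-dihydroxyphenyl]prop-2-en-1-one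
Product: 30 (2E)-1-{3-[(1S,5S,6S)-6-[2,4-dihydroxy-3-(3-methylbut-2-enyl)benzoyl]-5-(4-hydroxyphenyl)-3-methylcyclohex-2-en-1-yl]-2,4-dihydroxyphenyl}-3-(2,4-dihydroxyphenyl)prop-2-en-1-one
Conditions: 3 M aq. HCl, MeOH, rt, dark; then NaHCO3
Reagents that add atoms: none
Why: Acid-catalysed acetal exchange removes the four MOM groups; at room temperature the prenyl group, the enone and the ketone α-centre are expected to survive.

**Compound list**

1 | 2-iodobenzene-1,3-diol | Oc1cccc(O)c1I | starting material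
2 | 2-iodo-3-(triisopropylsilyloxy)phenol | Oc1cccc(O[Si](C(C)C)(C(C)C)C(C)C)c1I | intermediate
3 | 2-methylbut-1-en-3-yne | CC(=C)C#C | starting material
4 | 4,4,5,5-tetramethyl-2-[(1E)-3-methylbuta-1,3-dienyl]-1,3,2-dioxaborolane | CC(=C)/C=C/B1OC(C)(C)C(C)(C)O1 | intermediate
5 | 2-[(1E)-3-methylbuta-1,3-dienyl]-3-(triisopropylsilyloxy)phenol | CC(=C)/C=C/c1c(O)cccc1O[Si](C(C)C)(C(C)C)C(C)C | intermediate
6 | 4-hydroxybenzaldehyde | O=Cc1ccc(O)cc1 | starting material
7 | 4-(triisopropylsilyloxy)benzaldehyde | O=Cc1ccc(O[Si](C(C)C)(C(C)C)C(C)C)cc1 | intermediate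
8 | [4-(2,2-dibromoethenyl)phenoxy]triisopropylsilane | BrC(Br)=Cc1ccc(O[Si](C(C)C)(C(C)C)C(C)C)cc1 | intermediate
9 | lithium [4-(triisopropylsilyloxy)phenyl]acetylide | [Li]C#Cc1ccc(O[Si](C(C)C)(C(C)C)C(C)C)cc1 | intermediate
10 | 3-[4-(triisopropylsilyloxy)phenyl]prop-2-ynoic acid | OC(=O)C#Cc1ccc(O[Si](C(C)C)(C(C)C)C(C)C)cc1 | intermediate
11 | 2-[(1E)-3-methylbuta-1,3-dienyl]-3-(triisopropylsilyloxy)phenyl 3-[4-(triisopropylsilyloxy)phenyl]prop-2-ynoate | CC(=C)/C=C/c1c(OC(=O)C#Cc2ccc(O[Si](C(C)C)(C(C)C)C(C)C)cc2)cccc1O[Si](C(C)C)(C(C)C)C(C)C | intermediate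
12 | 2-[(1E)-3-methylbuta-1,3-dienyl]-3-(triisopropylsilyloxy)phenyl (2Z)-3-[4-(triisopropylsilyloxy)phenyl]prop-2-enoate | CC(=C)/C=C/c1c(OC(=O)/C=C\c2ccc(O[Si](C(C)C)(C(C)C)C(C)C)cc2)cccc1O[Si](C(C)C)(C(C)C)C(C)C | intermediate
13 | (6aS,7S,10aS)-9-methyl-1-(triisopropylsilyloxy)-7-[4-(triisopropylsilyloxy)phenyl]-6a,7,8,10a-tetrahydro-6H-benzo[c]chromen-6-one (trans-fused lactone, H-6a/H-7 cis) | O=C1[C@@H]2[C@@H](c3c(O1)cccc3O[Si](C(C)C)(C(C)C)C(C)C)C=C(C)C[C@@H]2c2ccc(O[Si](C(C)C)(C(C)C)C(C)C)cc2 | intermediate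
14 | benzene-1,3-diol | Oc1cccc(O)c1 | starting material
15 | 1,3-bis(methoxymethoxy)benzene | COCOc1cccc(OCOC)c1 | intermediate
16 | 1-bromo-3-methylbut-2-ene | CC(C)=CCBr | starting material
17 | [2,6-bis(methoxymethoxy)phenyl]lithium | [Li]c1c(OCOC)cccc1OCOC | intermediate
18 | 1,3-bis(methoxymethoxy)-2-(3-methylbut-2-enyl)benzene | CC(C)=CCc1c(OCOC)cccc1OCOC | intermediate
19 | 1-bromo-2,4-bis(methoxymethoxy)-3-(3-methylbut-2-enyl)benzene | CC(C)=CCc1c(OCOC)ccc(Br)c1OCOC | intermediate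
20 | [2,4-bis(methoxymethoxy)-3-(3-methylbut-2-enyl)phenyl]lithium | CC(C)=CCc1c(OCOC)ccc([Li])c1OCOC | intermediate
21 | [2,4-bis(methoxymethoxy)-3-(3-methylbut-2-enyl)phenyl]{(1S,2S,6S)-2-[2-hydroxy-6-(triisopropylsilyloxy)phenyl]-4-methyl-6-[4-(triisopropylsilyloxy)phenyl]cyclohex-3-en-1-yl}methanone | CC(C)=CCc1c(OCOC)ccc(C(=O)[C@@H]2[C@@H](c3c(O)cccc3O[Si](C(C)C)(C(C)C)C(C)C)C=C(C)C[C@@H]2c2ccc(O[Si](C(C)C)(C(C)C)C(C)C)cc2)c1OCOC | intermediate
22 | 3-{(1S,5S,6S)-6-[2,4-bis(methoxymethoxy)-3-(3-methylbut-2-enyl)benzoyl]-3-methyl-5-[4-(triisopropylsilyloxy)phenyl]cyclohex-2-en-1-yl}-2-hydroxy-4-(triisopropylsilyloxy)benzaldehyde | CC(C)=CCc1c(OCOC)ccc(C(=O)[C@@H]2[C@@H](c3c(O)c(C=O)ccc3O[Si](C(C)C)(C(C)C)C(C)C)C=C(C)C[C@@H]2c2ccc(O[Si](C(C)C)(C(C)C)C(C)C)cc2)c1OCOC | intermediate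
23 | 2,4-dihydroxybenzaldehyde | O=Cc1ccc(O)cc1O | starting material
24 | 2,4-bis(methoxymethoxy)benzaldehyde | O=Cc1ccc(OCOC)cc1OCOC | intermediate
25 | 1-[(E)-2-iodoethenyl]-2,4-bis(methoxymethoxy)benzene | I/C=C/c1ccc(OCOC)cc1OCOC | intermediate
26 | {(E)-2-[2,4-bis(methoxymethoxy)phenyl]ethenyl}chromium dichloride (trivalent chromium) | Cl[Cr](Cl)/C=C/c1ccc(OCOC)cc1OCOC | intermediate
27 | (2E)-3-[2,4-bis(methoxymethoxy)phenyl]-1-[3-{(1S,5S,6S)-6-[2,4-bis(methoxymethoxy)-3-(3-methylbut-2-enyl)benzoyl]-3-methyl-5-[4-(triisopropylsilyloxy)phenyl]cyclohex-2-en-1-yl}-2-hydroxy-4-(triisopropylsilyloxy)phenyl]prop-2-en-1-ol, both epimers at the carbinol carbon | CC(C)=CCc1c(OCOC)ccc(C(=O)[C@@H]2[C@@H](c3c(O)c(C(O)/C=C/c4ccc(OCOC)cc4OCOC)ccc3O[Si](C(C)C)(C(C)C)C(C)C)C=C(C)C[C@@H]2c2ccc(O[Si](C(C)C)(C(C)C)C(C)C)cc2)c1OCOC | intermediate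
28 | (2E)-3-[2,4-bis(methoxymethoxy)phenyl]-1-[3-{(1S,5S,6S)-6-[2,4-bis(methoxymethoxy)-3-(3-methylbut-2-enyl)benzoyl]-3-methyl-5-[4-(triisopropylsilyloxy)phenyl]cyclohex-2-en-1-yl}-2-hydroxy-4-(triisopropylsilyloxy)phenyl]prop-2-en-1-one | CC(C)=CCc1c(OCOC)ccc(C(=O)[C@@H]2[C@@H](c3c(O)c(C(=O)/C=C/c4ccc(OCOC)cc4OCOC)ccc3O[Si](C(C)C)(C(C)C)C(C)C)C=C(C)C[C@@H]2c2ccc(O[Si](C(C)C)(C(C)C)C(C)C)cc2)c1OCOC | intermediate
29 | (2E)-3-[2,4-bis(methoxymethoxy)phenyl]-1-[3-{(1S,5S,6S)-6-[2,4-bis(methoxymethoxy)-3-(3-methylbut-2-enyl)benzoyl]-5-(4-hydroxyphenyl)-3-methylcyclohex-2-en-1-yl}-2,4-dihydroxyphenyl]prop-2-en-1-one | CC(C)=CCc1c(OCOC)ccc(C(=O)[C@@H]2[C@@H](c3c(O)c(C(=O)/C=C/c4ccc(OCOC)cc4OCOC)ccc3O)C=C(C)C[C@@H]2c2ccc(O)cc2)c1OCOC | intermediate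
30 | (2E)-1-{3-[(1S,5S,6S)-6-[2,4-dihydroxy-3-(3-methylbut-2-enyl)benzoyl]-5-(4-hydroxyphenyl)-3-methylcyclohex-2-en-1-yl]-2,4-dihydroxyphenyl}-3-(2,4-dihydroxyphenyl)prop-2-en-1-one (CNP0218862.3) | CC(C)=CCc1c(O)ccc(C(=O)[C@@H]2[C@@H](c3c(O)ccc(C(=O)/C=C/c4ccc(O)cc4O)c3O)C=C(C)C[C@@H]2c2ccc(O)cc2)c1O | target

**Totals and risks**

Total step count: 20. Longest linear sequence: 12 steps (6, 7, 8, 10, 11, 12, 13, 21, 22, 27, 28, 29, 30).

The three steps most likely to fail:

Step 9 (the proposed new step). The level of enantioselection is unproven, and the facial assignment would have to be confirmed by X-ray analysis of 13 (both antipodes of the catalyst are equally accessible). The endo (cis-fused) closure may compete. The Lewis acid may also isomerise the electron-rich Z cinnamate to the E ester before it cyclises. The fallback sets out from 12 and uses only known chemistry: 12 is heated without catalyst in degassed toluene with a trace of BHT at about 140 °C in a sealed tube. This thermal ester-tethered intramolecular Diels–Alder reaction gives the racemic trans-fused lactone, that is 13 together with the enantiomeric (6aR,7R,10aR)-lactone F1. The two are separated by preparative supercritical-fluid chromatography on a chiral polysaccharide phase, and the route is rejoined at 13.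

Step 13. The aryllithium may deprotonate the lactone at C-6a (epimerisation) or add twice. The fallback sets out from 13. The lactone is opened with Me(MeO)NH·HCl and AlMe3 in CH2Cl2 to the phenolic Weinreb amide F2. Its phenol is capped with TESCl and imidazole to give the triethylsilyl ether F3. Aryllithium 20 is then added at −78 °C; the chelated tetrahedral intermediate prevents over-addition and gives the ketone triethylsilyl ether F4. K2CO3 in MeOH at 0 °C removes the aryl triethylsilyl group selectively, which returns the route to 21.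

Step 8. The diene may be partly reduced, or some E ester may form. The fallback sets out from 7 and makes the Z alkene before the diene is present. Still–Gennari olefination of 7 with methyl bis(2,2,2-trifluoroethyl)phosphonoacetate, KN(SiMe3)2 and 18-crown-6 in THF at −78 °C gives the methyl (Z)-3-[4-(triisopropylsilyloxy)phenyl]prop-2-enoate F5. Neutral ester cleavage with Me3SnOH in 1,2-dichloroethane at 70 °C gives the (Z)-acid F6. This is esterified with phenol 5 (DIC, catalytic DMAP·HCl, CH2Cl2, −20 °C) to rejoin the route at 12, bypassing 8 to 11.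

**Further compounds**

F1 | step 9 | (6aR,7R,10aR)-9-methyl-1-(triisopropylsilyloxy)-7-[4-(triisopropylsilyloxy)phenyl]-6a,7,8,10a-tetrahydro-6H-benzo[c]chromen-6-one | O=C1[C@H]2[C@H](c3c(O1)cccc3O[Si](C(C)C)(C(C)C)C(C)C)C=C(C)C[C@H]2c2ccc(O[Si](C(C)C)(C(C)C)C(C)C)cc2
F2 | step 13 | (1S,2S,6S)-2-[2-hydroxy-6-(triisopropylsilyloxy)phenyl]-N-methoxy-N,4-dimethyl-6-[4-(triisopropylsilyloxy)phenyl]cyclohex-3-ene-1-carboxamide | CON(C)C(=O)[C@@H]1[C@@H](c2c(O)cccc2O[Si](C(C)C)(C(C)C)C(C)C)C=C(C)C[C@@H]1c1ccc(O[Si](C(C)C)(C(C)C)C(C)C)cc1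
F3 | step 13 | (1S,2S,6S)-N-methoxy-N,4-dimethyl-2-[2-(triethylsilyloxy)-6-(triisopropylsilyloxy)phenyl]-6-[4-(triisopropylsilyloxy)phenyl]cyclohex-3-ene-1-carboxamide | CON(C)C(=O)[C@@H]1[C@@H](c2c(O[Si](CC)(CC)CC)cccc2O[Si](C(C)C)(C(C)C)C(C)C)C=C(C)C[C@@H]1c1ccc(O[Si](C(C)C)(C(C)C)C(C)C)cc1
F4 | step 13 | [2,4-bis(methoxymethoxy)-3-(3-methylbut-2-enyl)phenyl]{(1S,2S,6S)-4-methyl-2-[2-(triethylsilyloxy)-6-(triisopropylsilyloxy)phenyl]-6-[4-(triisopropylsilyloxy)phenyl]cyclohex-3-en-1-yl}methanone | CC(C)=CCc1c(OCOC)ccc(C(=O)[C@@H]2[C@@H](c3c(O[Si](CC)(CC)CC)cccc3O[Si](C(C)C)(C(C)C)C(C)C)C=C(C)C[C@@H]2c2ccc(O[Si](C(C)C)(C(C)C)C(C)C)cc2)c1OCOC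
F5 | step 8 | methyl (2Z)-3-[4-(triisopropylsilyloxy)phenyl]prop-2-enoate | COC(=O)/C=C\c1ccc(O[Si](C(C)C)(C(C)C)C(C)C)cc1
F6 | step 8 | (2Z)-3-[4-(triisopropylsilyloxy)phenyl]prop-2-enoic acid | OC(=O)/C=C\c1ccc(O[Si](C(C)C)(C(C)C)C(C)C)cc1
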